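The benzylic C–O bond of the secondary alcohol is the bond on which everything rests. Its carbon carries the 3,4-dimethoxyphenyl ring, and the carbon that ends up as the allylic-chain CH= lies three bonds further along, so the alcohol oxygen and the future alkene carbon fit into one γ-butyrolactone ring. A single dehydrogenative lactonisation of the veratryl CH2 of an open-chain acid makes that C–O bond, closes the five-membered ring and sets the carbinol stereocentre trans to the existing one. Its precursor is (R)-4-(3,4-dimethoxyphenyl)-3-(methoxycarbonyl)butanoic acid, reached by Stobbe condensation and asymmetric hydrogenation. Lactol olefination and a late primary esterification complete the target.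

Key step: step 3

Remark: the (S,S)-enantiomer of Et-DuPhos is assumed to deliver the (R)-acid 4, as is usual for β-substituted itaconate half-esters; if a trial shows the opposite sense, the (R,R)-ligand is used and nothing else changes.

Step 1
Reactants: 1 veratraldehyde (3,4-dimethoxybenzaldehyde); 2 dimethyl succinate
Product: 3 (E)-4-(3,4-dimethoxyphenyl)-3-(methoxycarbonyl)but-3-enoic acid
Conditions: NaOMe (1.5 equiv), MeOH, reflux; then aq. HCl
Reagents that add atoms: none
Why: Stobbe condensation: the succinate enolate adds to the aldehyde, the aldolate closes onto the distal ester to a paraconate, and base-induced E1cB opening of that lactone should deliver the conjugated (E)-alkylidene half-ester with its free carboxyl on the CH2 arm.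

Step 2
Reactants: 3 (E)-4-(3,4-dimethoxyphenyl)-3-(methoxycarbonyl)but-3-enoic acid
Product: 4 (R)-4-(3,4-dimethoxyphenyl)-3-(methoxycarbonyl)butanoic acid
Conditions: H2 (5 bar), [Rh(cod)((S,S)-Et-DuPhos)]BF4 (0.5 mol %), NaOMe (0.1 equiv), MeOH, rt
Reagents that add atoms: none
Why: Rh-catalysed asymmetric hydrogenation of a β-aryl itaconate half-ester: carboxylate and alkene bind the cationic rhodium bisphospholane as a chelate, the C2-symmetric ligand exposes one alkene face, and C-3 should be set as R under catalyst control while arene, ester and acid stay inert.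

Step 3
Reactants: 4 (R)-4-(3,4-dimethoxyphenyl)-3-(methoxycarbonyl)butanoic acid
Product: 5 methyl (2S,3S)-2-(3,4-dimethoxyphenyl)-5-oxotetrahydrofuran-3-carboxylate (trans lactone)
Conditions: DDQ (1.3 equiv), 4 Å MS, ClCH2CH2Cl, rt → 60 °C
Reagents that add atoms: none
Why: DDQ should form a charge-transfer complex with the dimethoxyarene and abstract hydride from the only benzylic CH2, giving a cation stabilised by the para methoxy group; the tethered carboxylic acid captures it and the proton passes to the hydroquinone anion. The closest known reaction type is the DDQ-mediated dehydrogenative lactonisation of electron-rich 4-arylbutanoic acids, together with the related DDQ cyclisation of lignan diols to 2-aryltetrahydrofurans. The γ-lactone closes in a 5-exo-trig mode, the carboxyl oxygen attacking the cationic carbon whose C=aryl π bond lies outside the new ring. The new benzylic stereocentre is set under substrate control by C-3: in the envelope transition state the aryl and methoxycarbonyl groups avoid each other, so the trans (2S,3S) lactone should form, and it is also the thermodynamic isomer reachable by re-ionisation of the benzylic C–O bond. The step needs site selectivity, inherent because only one C–H is benzylic, and chemoselectivity for O-capture over loss of the C-3 proton or capture by water; the 1,4 placement of the acid, base-free conditions and molecular sieves secure this. The C-3 carboxyl is kept as its methyl ester because a free acid β to the cation would invite decarboxylative fragmentation, and the neutral product is then freed from unreacted acid and hydroquinone by a bicarbonate wash.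

Step 4
Reactants: 5 methyl (2S,3S)-2-(3,4-dimethoxyphenyl)-5-oxotetrahydrofuran-3-carboxylate
Product: 7 (2S,3S)-2-(3,4-dimethoxyphenyl)-5-oxotetrahydrofuran-3-carboxylic acid, via dilithium hydroxy-succinate 6 (not isolated)
Conditions: LiOH (3 equiv), THF/H2O, 0 °C → rt; then 1 M HCl (pH 1–2), rt
Reagents that add atoms: lithium hydroxide, [Li+].[OH-]
Why: Ester saponification followed by acid-induced γ-lactonisation: hydroxide should attack the lactone and ester carbonyls much faster than it removes the C-3 proton (so neither epimerisation nor E1cB loss of the carboxylate intervenes), and on acidification only the CH2CO2H arm can reach the benzylic hydroxyl through a five-membered ring, so the trans lactone re-forms with both stereocentres untouched.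

Step 5
Reactants: 7 (2S,3S)-2-(3,4-dimethoxyphenyl)-5-oxotetrahydrofuran-3-carboxylic acid
Product: 8 (4R,5S)-5-(3,4-dimethoxyphenyl)-4-(hydroxymethyl)dihydrofuran-2(3H)-one
Conditions: BH3·SMe2 (1.5 equiv), THF, 0 °C → rt; MeOH
Reagents that add atoms: none
Why: Chemoselective borane reduction of a carboxylic acid: BH3 converts the acid via its acyloxyborane into the primary alcohol far faster than it attacks the lactone carbonyl, so only the C-3 carboxyl should be reduced and no stereocentre is touched.

Step 6
Reactants: 8 (4R,5S)-5-(3,4-dimethoxyphenyl)-4-(hydroxymethyl)dihydrofuran-2(3H)-one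
Product: 9 (4R,5S)-4-{[(tert-butyldimethylsilyl)oxy]methyl}-5-(3,4-dimethoxyphenyl)dihydrofuran-2(3H)-one
Conditions: TBSCl, imidazole, CH2Cl2, 0 °C → rt
Reagents that add atoms: tert-butyldimethylsilyl chloride, CC(C)(C)[Si](C)(C)Cl
Why: Silyl ether protection: the unhindered primary hydroxyl should be silylated under mild conditions that leave the lactone closed, so that the following hydride and carbanion steps meet a single acidic site.

Step 7
Reactants: 9 (4R,5S)-4-{[(tert-butyldimethylsilyl)oxy]methyl}-5-(3,4-dimethoxyphenyl)dihydrofuran-2(3H)-one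
Product: 10 (4R,5S)-4-{[(tert-butyldimethylsilyl)oxy]methyl}-5-(3,4-dimethoxyphenyl)tetrahydrofuran-2-ol (mixture of anomers)
Conditions: i-Bu2AlH (1.1 equiv), CH2Cl2, −78 °C; aq. potassium sodium tartrate
Reagents that add atoms: none
Why: Half-reduction of a γ-lactone with i-Bu2AlH: one hydride adds to the lactone carbonyl and the tetrahedral aluminium lactolate is stable at −78 °C, so hydrolysis should give the lactol without over-reduction while silyl and aryl ethers are inert.

Step 8
Reactants: 10 (4R,5S)-4-{[(tert-butyldimethylsilyl)oxy]methyl}-5-(3,4-dimethoxyphenyl)tetrahydrofuran-2-ol; 11 diethyl (4-methoxybenzyl)phosphonate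
Product: 14 (1S,2R)-1-(3,4-dimethoxyphenyl)-2-[(2E)-3-(4-methoxyphenyl)prop-2-en-1-yl]propane-1,3-diol, via potassium phosphonate carbanion 12 (not isolated), via primary TBS ether 13 (not isolated)
Conditions: 11 (1.5 equiv), KOt-Bu (2.6 equiv), THF, 0 °C; 10, 0 °C → rt; then n-Bu4NF (2 equiv), rt; aq. NH4Cl
Reagents that add atoms: none
Why: Horner–Wadsworth–Emmons olefination of a lactol: the potassium lactolate is in equilibrium with the open hydroxy-aldehyde, which the semi-stabilised benzylic phosphonate carbanion should convert into the (E)-styrene by reversible addition and elimination of diethyl phosphate; neither stereocentre is α to the aldehyde, and fluoride then strips the silyl group from whichever oxygen it occupies, so silyl migration to the freed benzylic alkoxide is of no consequence.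

Step 9
Reactants: 15 crotonaldehyde ((E)-but-2-enal)
Product: 17 (Z)-2-bromobut-2-enal, via 2,3-dibromobutanal 16 (not isolated)
Conditions: Br2, CH2Cl2, 0 °C; then Et3N, 0 °C → rt
Reagents that add atoms: bromine, BrBr
Why: Alkene bromination followed by dehydrobromination: anti addition of Br2 gives the dibromide, and triethylamine removes the acidic α-proton and expels the β-bromide through the enolate (E1cB), which should lead to the more stable α-bromo enal with the methyl group trans to the formyl group, i.e. the Z isomer.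

Step 10
Reactants: 17 (Z)-2-bromobut-2-enal
Product: 18 (Z)-2-bromobut-2-en-1-ol
Conditions: NaBH4, CeCl3·7H2O, MeOH, 0 °C
Reagents that add atoms: none
Why: Luche 1,2-reduction: NaBH4 with CeCl3 should reduce the aldehyde carbonyl selectively, leaving the C=C bond, its Z geometry and the vinylic bromide intact.

Step 11
Reactants: 18 (Z)-2-bromobut-2-en-1-ol
Product: 19 {[(Z)-2-bromobut-2-en-1-yl]oxy}(tert-butyl)dimethylsilane
Conditions: TBSCl, imidazole, CH2Cl2, rt
Reagents that add atoms: tert-butyldimethylsilyl chloride, CC(C)(C)[Si](C)(C)Cl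
Why: Silyl ether protection: the primary allylic alcohol is masked so that no acidic proton interferes with the halogen–lithium exchange and this hydroxyl cannot compete in the later esterification.

Step 12
Reactants: 19 {[(Z)-2-bromobut-2-en-1-yl]oxy}(tert-butyl)dimethylsilane
Product: 21 (Z)-2-({[tert-butyl(dimethyl)silyl]oxy}methyl)but-2-enoic acid, via vinyllithium 20 (not isolated)
Conditions: t-BuLi (2.1 equiv), Et2O, −78 °C; CO2, −78 → 0 °C; then 1 M HCl (pH 3)
Reagents that add atoms: carbon dioxide, O=C=O
Why: Bromine–lithium exchange and carboxylation: t-BuLi exchanges the vinylic bromide with retention, the vinyllithium is configurationally stable at −78 °C in ether (where O→C silyl shift is slow), and CO2 should place the carboxyl where bromine was, cis to the methyl group, which defines the Z acid.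

Step 13
Reactants: 14 (1S,2R)-1-(3,4-dimethoxyphenyl)-2-[(2E)-3-(4-methoxyphenyl)prop-2-en-1-yl]propane-1,3-diol; 21 (Z)-2-({[tert-butyl(dimethyl)silyl]oxy}methyl)but-2-enoic acid
Product: 22 (2R,3S)-3-(3,4-dimethoxyphenyl)-3-hydroxy-2-[(2E)-3-(4-methoxyphenyl)prop-2-en-1-yl]propyl (2Z)-2-({[tert-butyl(dimethyl)silyl]oxy}methyl)but-2-enoate
Conditions: 21 (1.05 equiv), EDC·HCl (1.3 equiv), DMAP (0.1 equiv), CH2Cl2, −20 → 0 °C
Reagents that add atoms: none
Why: Steglich esterification (carbodiimide, catalytic DMAP): the activated α-branched acid should acylate the unhindered primary hydroxyl much faster than the hindered secondary benzylic one, and low temperature with little DMAP keeps the Z alkene from isomerising.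

Step 14
Reactants: 22 (2R,3S)-3-(3,4-dimethoxyphenyl)-3-hydroxy-2-[(2E)-3-(4-methoxyphenyl)prop-2-en-1-yl]propyl (2Z)-2-({[tert-butyl(dimethyl)silyl]oxy}methyl)but-2-enoate
Product: 23 (2R,3S)-3-(3,4-dimethoxyphenyl)-3-hydroxy-2-[(2E)-3-(4-methoxyphenyl)prop-2-en-1-yl]propyl (2Z)-2-(hydroxymethyl)but-2-enoate (CNP0280662.1)
Conditions: HF·pyridine, pyridine, THF, 0 °C → rt
Reagents that add atoms: none
Why: Fluoride-mediated desilylation: pyridine-buffered HF should cleave the primary allylic Si–O bond by forming the strong Si–F bond under near-neutral conditions, which leave the ester, both alkenes and the electron-rich benzylic alcohol untouched and give no opening for base-induced acyl migration.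

Compound list
1 | veratraldehyde (3,4-dimethoxybenzaldehyde) | COc1ccc(C=O)cc1OC | starting material
2 | dimethyl succinate | COC(=O)CCC(=O)OC | starting material
3 | (E)-4-(3,4-dimethoxyphenyl)-3-(methoxycarbonyl)but-3-enoic acid | COC(=O)/C(CC(=O)O)=C/c1ccc(OC)c(OC)c1 | intermediate
4 | (R)-4-(3,4-dimethoxyphenyl)-3-(methoxycarbonyl)butanoic acid | COC(=O)[C@@H](CC(=O)O)Cc1ccc(OC)c(OC)c1 | intermediate
5 | methyl (2S,3S)-2-(3,4-dimethoxyphenyl)-5-oxotetrahydrofuran-3-carboxylate (trans) | COC(=O)[C@H]1CC(=O)O[C@@H]1c2ccc(OC)c(OC)c2 | intermediate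
6 | dilithium (S)-2-[(S)-(3,4-dimethoxyphenyl)(hydroxy)methyl]succinate | [Li+].[Li+].[O-]C(=O)C[C@H](C(=O)[O-])[C@H](O)c1ccc(OC)c(OC)c1 | intermediate (not isolated)
7 | (2S,3S)-2-(3,4-dimethoxyphenyl)-5-oxotetrahydrofuran-3-carboxylic acid | OC(=O)[C@H]1CC(=O)O[C@@H]1c2ccc(OC)c(OC)c2 | intermediate
8 | (4R,5S)-5-(3,4-dimethoxyphenyl)-4-(hydroxymethyl)dihydrofuran-2(3H)-one | OC[C@H]1CC(=O)O[C@@H]1c2ccc(OC)c(OC)c2 | intermediate
9 | (4R,5S)-4-{[(tert-butyldimethylsilyl)oxy]methyl}-5-(3,4-dimethoxyphenyl)dihydrofuran-2(3H)-one | CC(C)(C)[Si](C)(C)OC[C@H]1CC(=O)O[C@@H]1c2ccc(OC)c(OC)c2 | intermediate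
10 | (4R,5S)-4-{[(tert-butyldimethylsilyl)oxy]methyl}-5-(3,4-dimethoxyphenyl)tetrahydrofuran-2-ol, anomeric mixture | CC(C)(C)[Si](C)(C)OC[C@H]1CC(O)O[C@@H]1c2ccc(OC)c(OC)c2 | intermediate
11 | diethyl (4-methoxybenzyl)phosphonate | CCOP(=O)(OCC)Cc1ccc(OC)cc1 | starting material
12 | potassium salt of the carbanion of diethyl (4-methoxybenzyl)phosphonate | CCOP(=O)(OCC)[CH-]c1ccc(OC)cc1.[K+] | intermediate (not isolated)
13 | (1S,2R,4E)-2-{[(tert-butyldimethylsilyl)oxy]methyl}-1-(3,4-dimethoxyphenyl)-5-(4-methoxyphenyl)pent-4-en-1-ol | CC(C)(C)[Si](C)(C)OC[C@@H](C/C=C/c1ccc(OC)cc1)[C@H](O)c1ccc(OC)c(OC)c1 | intermediate (not isolated)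
14 | (1S,2R)-1-(3,4-dimethoxyphenyl)-2-[(2E)-3-(4-methoxyphenyl)prop-2-en-1-yl]propane-1,3-diol | OC[C@@H](C/C=C/c1ccc(OC)cc1)[C@H](O)c1ccc(OC)c(OC)c1 | intermediate
15 | crotonaldehyde ((E)-but-2-enal) | C/C=C/C=O | starting material
16 | 2,3-dibromobutanal, racemic anti adduct (2R,3S shown) | C[C@H](Br)[C@H](Br)C=O | intermediate (not isolated)
17 | (Z)-2-bromobut-2-enal | C/C=C(\Br)C=O | intermediate
18 | (Z)-2-bromobut-2-en-1-ol | C/C=C(\Br)CO | intermediate
19 | {[(Z)-2-bromobut-2-en-1-yl]oxy}(tert-butyl)dimethylsilane | C/C=C(\Br)CO[Si](C)(C)C(C)(C)C | intermediate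
20 | [(E)-1-{[tert-butyl(dimethyl)silyl]oxy}but-2-en-2-yl]lithium (lithium cis to methyl, geometry of 19 retained) | C/C=C(\[Li])CO[Si](C)(C)C(C)(C)C | intermediate (not isolated)
21 | (Z)-2-({[tert-butyl(dimethyl)silyl]oxy}methyl)but-2-enoic acid | C/C=C(/CO[Si](C)(C)C(C)(C)C)C(=O)O | intermediate
22 | (2R,3S)-3-(3,4-dimethoxyphenyl)-3-hydroxy-2-[(2E)-3-(4-methoxyphenyl)prop-2-en-1-yl]propyl (2Z)-2-({[tert-butyl(dimethyl)silyl]oxy}methyl)but-2-enoate | C/C=C(/CO[Si](C)(C)C(C)(C)C)C(=O)OC[C@@H](C/C=C/c1ccc(OC)cc1)[C@H](O)c1ccc(OC)c(OC)c1 | intermediate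
23 | (2R,3S)-3-(3,4-dimethoxyphenyl)-3-hydroxy-2-[(2E)-3-(4-methoxyphenyl)prop-2-en-1-yl]propyl (2Z)-2-(hydroxymethyl)but-2-enoate | C/C=C(/CO)C(=O)OC[C@@H](C/C=C/c1ccc(OC)cc1)[C@H](O)c1ccc(OC)c(OC)c1 | target

Total step count: 14 (steps 1–8 main chain, steps 9–12 acid side chain, steps 13–14 union and release).
Longest linear sequence: 10 steps (1, 2, 3, 4, 5, 6, 7, 8, 13, 14).

Steps most likely to fail

Step 3. Hydride abstraction may be sluggish because the neighbouring ester lowers the stability of the benzylic cation. Once formed, the cation may lose the C-3 proton instead of being captured, which would return the achiral alkylidene succinate and erase the hydrogenation-derived centre. Traces of water may also intercept it, leading on to the aryl ketone. The fallback makes the benzylic C–O bond by an aldol reaction instead of a C–H oxidation; it sets out from veratraldehyde 1 and comes back to the route at lactone acid 7. (S)-4-Benzyl-1,3-oxazolidin-2-one is N-acylated with methyl 4-chloro-4-oxobutanoate (n-BuLi, THF, −78 °C) to give (S)-4-benzyl-3-(4-methoxy-4-oxobutanoyl)-1,3-oxazolidin-2-one F1. Its Z boron enolate (n-Bu2BOTf, i-Pr2NEt, CH2Cl2, −78 → 0 °C) should add to 1 in an Evans syn-aldol reaction to give (S)-4-benzyl-3-[(S)-2-[(S)-(3,4-dimethoxyphenyl)(hydroxy)methyl]-4-methoxy-4-oxobutanoyl]-1,3-oxazolidin-2-one F2. The syn adduct closes onto its methyl ester (catalytic PPTS, CH2Cl2) to the trans lactone imide (S)-4-benzyl-3-[(2S,3S)-2-(3,4-dimethoxyphenyl)-5-oxotetrahydrofuran-3-carbonyl]-1,3-oxazolidin-2-one F3. LiOH/H2O2 (THF/H2O, 0 °C) then removes the auxiliary and, after acidification, gives 7.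

Step 8. The transient hydroxy-aldehyde may enolise and self-condense under the strongly basic conditions, the lactolate may open too slowly, or E-selectivity may erode. The fallback builds the styrene by alkene metathesis; it sets out from lactol 10 and comes back to the route at silyl ether 13. Wittig methylenation of 10 (Ph3PCH3Br, KOt-Bu, THF, 0 °C → rt) should give (1S,2R)-2-{[(tert-butyldimethylsilyl)oxy]methyl}-1-(3,4-dimethoxyphenyl)pent-4-en-1-ol F4. Cross-metathesis of this terminal alkene with an excess of 4-methoxystyrene (second-generation Grubbs catalyst, CH2Cl2, 40 °C) should give the E-styrene 13, which is desilylated with n-Bu4NF to 14 as in step 8.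

Step 13. The secondary benzylic hydroxyl may compete for the acyl group, giving regioisomeric or doubly acylated material, and the activated acid may isomerise from Z to E by conjugate addition and elimination of DMAP. The fallback removes the site-selectivity question by full protection; it sets out from 13, isolated by working up step 8 before fluoride is added, and comes back to the route at target 23. Silylation of the secondary hydroxyl (TBSOTf, 2,6-lutidine, CH2Cl2, −78 °C) gives tert-butyl{[(1S,2R,4E)-2-{[(tert-butyldimethylsilyl)oxy]methyl}-1-(3,4-dimethoxyphenyl)-5-(4-methoxyphenyl)pent-4-en-1-yl]oxy}dimethylsilane F5. Selective cleavage of the primary silyl ether (HF·pyridine, pyridine, THF, 0 °C) should give (2R,3S)-3-[(tert-butyldimethylsilyl)oxy]-3-(3,4-dimethoxyphenyl)-2-[(2E)-3-(4-methoxyphenyl)prop-2-en-1-yl]propan-1-ol F6. Its only free hydroxyl is esterified with 21 through the mixed anhydride with 2,4,6-trichlorobenzoyl chloride (Et3N, toluene, no DMAP) to give (2R,3S)-3-[(tert-butyldimethylsilyl)oxy]-3-(3,4-dimethoxyphenyl)-2-[(2E)-3-(4-methoxyphenyl)prop-2-en-1-yl]propyl (2Z)-2-({[tert-butyl(dimethyl)silyl]oxy}methyl)but-2-enoate F7. Removal of both silyl groups (HF·pyridine, pyridine, THF, rt) gives 23.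

Further compounds
F1 | step 3 | (S)-4-benzyl-3-(4-methoxy-4-oxobutanoyl)-1,3-oxazolidin-2-one | COC(=O)CCC(=O)N1C(=O)OC[C@@H]1Cc2ccccc2
F2 | step 3 | (S)-4-benzyl-3-[(S)-2-[(S)-(3,4-dimethoxyphenyl)(hydroxy)methyl]-4-methoxy-4-oxobutanoyl]-1,3-oxazolidin-2-one | O=C(N1C(=O)OC[C@@H]1Cc2ccccc2)[C@@H](CC(=O)OC)[C@H](O)c3ccc(OC)c(OC)c3
F3 | step 3 | (S)-4-benzyl-3-[(2S,3S)-2-(3,4-dimethoxyphenyl)-5-oxotetrahydrofuran-3-carbonyl]-1,3-oxazolidin-2-one | O=C(N1C(=O)OC[C@@H]1Cc2ccccc2)[C@H]3CC(=O)O[C@@H]3c4ccc(OC)c(OC)c4
F4 | step 8 | (1S,2R)-2-{[(tert-butyldimethylsilyl)oxy]methyl}-1-(3,4-dimethoxyphenyl)pent-4-en-1-ol | CC(C)(C)[Si](C)(C)OC[C@@H](CC=C)[C@H](O)c1ccc(OC)c(OC)c1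
F5 | step 13 | tert-butyl{[(1S,2R,4E)-2-{[(tert-butyldimethylsilyl)oxy]methyl}-1-(3,4-dimethoxyphenyl)-5-(4-methoxyphenyl)pent-4-en-1-yl]oxy}dimethylsilane | CC(C)(C)[Si](C)(C)OC[C@@H](C/C=C/c1ccc(OC)cc1)[C@H](O[Si](C)(C)C(C)(C)C)c1ccc(OC)c(OC)c1
F6 | step 13 | (2R,3S)-3-[(tert-butyldimethylsilyl)oxy]-3-(3,4-dimethoxyphenyl)-2-[(2E)-3-(4-methoxyphenyl)prop-2-en-1-yl]propan-1-ol | OC[C@@H](C/C=C/c1ccc(OC)cc1)[C@H](O[Si](C)(C)C(C)(C)C)c1ccc(OC)c(OC)c1
F7 | step 13 | (2R,3S)-3-[(tert-butyldimethylsilyl)oxy]-3-(3,4-dimethoxyphenyl)-2-[(2E)-3-(4-methoxyphenyl)prop-2-en-1-yl]propyl (2Z)-2-({[tert-butyl(dimethyl)silyl]oxy}methyl)but-2-enoate | C/C=C(/CO[Si](C)(C)C(C)(C)C)C(=O)OC[C@@H](C/C=C/c1ccc(OC)cc1)[C@H](O[Si](C)(C)C(C)(C)C)c1ccc(OC)c(OC)c1
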